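**Plan**
- Retrosynthesis: the acetates come from diol 18, the diol from diester 17, and the C8–C17 bond from alkoxycarbonylation of the Δ7 enol triflate of ketone 15.
- Ring B (C5–C6–C7–C8–C9–C10) is then cut at C6–C7 and C9–C10. With C8 as a ketone and C5=C6 in place, ring B is the [3,3] product of a 6-alkenyl β-keto-δ-lactone: O–C6–C5=C10 (the tetrasubstituted alkene of ring A) is the allyl part and enol carbon C9 the other terminus; C6 is the aldehyde carbon of β-cyclocitral.
- Forward: the C11–C16 chain comes from half-ester 1 as bromide 4; alkylation of tert-butyl acetoacetate gives C7–C8–C9 with the chain attached, then bis-silyl diene 7.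
- One flask joins 7 to β-cyclocitral: aldol (C6–C7), lactonisation, Carroll-type shift (C9–C10) and loss of CO2 build ring B on ring A; C5–H, C17, reduction and acetylation follow.
- Stereochemistry: C13 from 1; C6 (temporary) from a Ti–BINOL aldol and relayed to quaternary C10 by the suprafacial shift; C9 by equilibration next to C8=O; C5 by protonation and hydrogenation anti to the axial C10 methyl.

Key step: step 5

Remark: (S)-BINOL/Ti(OiPr)4 is assumed to send the diene to the Si face of 8, as with aryl aldehydes; the antipodal ligand would be used if the sense proves opposite.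

Step 1
Reactants: 1 methyl hydrogen (R)-3-methylglutarate
Product: 3 (4S)-4-methyloxan-2-one, via hydroxy acid 2 (not isolated)
Conditions: LiBH4 (2.2 equiv), THF, 0 → 25 °C; then 2 M HCl, 25 °C
Reagents that add atoms: none
Why: Chemoselective hydride reduction then lactonisation: the lithium carboxylate formed first is inert to LiBH4 while the methyl ester is reduced, and acid closes the δ-lactone; the stereocentre is untouched and only its descriptor changes because the two arms swap rank.

Step 2
Reactants: 3 (4S)-4-methyloxan-2-one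
Product: 4 methyl (3R)-5-bromo-3-methylpentanoate
Conditions: HBr (gas), MeOH, 0 → 50 °C
Reagents that add atoms: hydrogen bromide (Br); methanol (CO)
Why: Acid-mediated lactone opening by bromide at the primary O–CH2 carbon (SN2) with Fischer esterification, the standard route from lactones to ω-bromo esters; the remote stereocentre is not involved.

Step 3
Reactants: 4 methyl (3R)-5-bromo-3-methylpentanoate; 5 tert-butyl acetoacetate
Product: 6 1-tert-butyl 7-methyl (5S)-2-acetyl-5-methylheptanedioate (both C2 epimers)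
Conditions: NaH, THF–DMF, 0 °C; then 4, NaI (cat.), 60 °C
Reagents that add atoms: none
Why: Acetoacetic ester alkylation (SN2 of the sodium enolate on the primary bromide, Finkelstein-assisted) joins C9 to C11; the new C9 centre forms as a mixture and is settled later.

Step 4
Reactants: 6 1-tert-butyl 7-methyl (5S)-2-acetyl-5-methylheptanedioate
Product: 7 methyl (3S)-6-[tert-butoxy(trimethylsilyloxy)methylidene]-3-methyl-7-(trimethylsilyloxy)oct-7-enoate
Conditions: Me3SiOTf (2.2 equiv), Et3N (2.6 equiv), Et2O, 0 → 25 °C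
Reagents that add atoms: trimethylsilyl trifluoromethanesulfonate (C[Si](C)(C)OS(=O)(=O)C(F)(F)F)
Why: Twofold soft enolisation of the β-keto ester should give the 1,3-bis(silyloxy)diene, the less basic isolated methyl ester staying untouched.

Step 5
Reactants: 7 methyl (3S)-6-[tert-butoxy(trimethylsilyloxy)methylidene]-3-methyl-7-(trimethylsilyloxy)oct-7-enoate; 8 β-cyclocitral (2,6,6-trimethylcyclohex-1-ene-1-carbaldehyde)
Product: 13 methyl (10R,13S)-8-oxo-17-norlabd-5-en-15-oate (both C9 epimers), via aldol adduct 9 (not isolated), via acylketene 10 (not isolated), via keto lactone 11 (not isolated), via keto acid 12 (not isolated)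
Conditions: Ti(OiPr)4 (10 mol%), (S)-BINOL (10 mol%), 4 Å MS, THF, −78 → −20 °C; CF3CO2H (cat.), H2O, 0 °C; then solvent change to mesitylene, 110 → 165 °C, one flask
Reagents that add atoms: none
Why: Proposed new method: the Ti–BINOL-bound aldehyde 8 is attacked on its Si face by the γ-carbon of 7 (vinylogous Mukaiyama aldol; C6–C7; (6S)-carbinol 9); on heating, 9 loses tert-butanol to acylketene 10, the C6 hydroxyl closes β-keto-δ-lactone 11, and its ester enol (C9=C(OH)–O–C6–C5=C10, an allyl vinyl ether) undergoes a Carroll-type [3,3]-sigmatropic shift that makes C9–C10 and breaks O–C6, after which β-keto acid 12 loses CO2. The closest known reaction types are the Carroll rearrangement of open-chain allyl β-keto esters and the ring-forming ester-enolate Claisen rearrangement of 6-alkenyl δ-lactones; the shift on a β-keto-δ-lactone, telescoped with its assembly, has not been shown. Ring B closes as a six-membered carbocycle by ring contraction of the lactone through a boat-shaped six-centre array, the lactone O–C(=O) unit leaving as CO2, not by a polar endo or exo attack. C10 is set by suprafacial 1,3-transfer of chirality from C6: C7 must end cis to C10 on the new C5=C6 bond, so only one transition-state geometry is open and the (6S)-lactone brings C9 to the face of C10 that leaves the methyl group β; C6 is set by the catalyst, C9 is left for later equilibration and C13 comes in from 1. The step needs γ- over α-attack of the diene and 1,2- over 1,4-addition (the α-carbon of 7 and C10 of 8 are both fully substituted), and the concerted shift must outrun ionisation or β-elimination of the allylic lactone, which the neutral, non-polar, base-free medium favours.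

Step 6
Reactants: 13 methyl (10R,13S)-8-oxo-17-norlabd-5-en-15-oate
Product: 15 methyl (5S,9R,10S,13S)-8-oxo-17-norlabdan-15-oate, via conjugated enone 14 (not isolated)
Conditions: DBU (0.2 equiv), PhMe, 60 °C; then H2 (1 atm), Pd/C, EtOAc, 25 °C; then NaOMe (0.1 equiv), MeOH, 25 °C
Reagents that add atoms: none
Why: Base-mediated alkene isomerisation should bring C5=C6 into conjugation by γ-protonation at C5 on the α face, anti to the axial C10 methyl and the 4β-methyl (trans ring fusion); heterogeneous hydrogenation then saturates C6=C7, and methoxide equilibration should leave the C9 side chain equatorial (β), the more stable epimer next to the ketone.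

Step 7
Reactants: 15 methyl (5S,9R,10S,13S)-8-oxo-17-norlabdan-15-oate
Product: 16 methyl (5S,9R,10S,13S)-8-(trifluoromethylsulfonyloxy)-17-norlabd-7-en-15-oate
Conditions: LiN(SiMe3)2 (1.1 equiv), THF, −78 °C; PhNTf2, −78 → 0 °C
Reagents that add atoms: N-phenylbis(trifluoromethanesulfonimide) (O=S(=O)(N(c1ccccc1)S(=O)(=O)C(F)(F)F)C(F)(F)F)
Why: Regioselective enol triflate formation: kinetic deprotonation takes the C7 methylene and not the tertiary C9–H next to quaternary C10, and O-sulfonylation fixes the Δ7 enol triflate; no stereocentre is touched.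

Step 8
Reactants: 16 methyl (5S,9R,10S,13S)-8-(trifluoromethylsulfonyloxy)-17-norlabd-7-en-15-oate
Product: 17 dimethyl (5S,9R,10S,13S)-labd-7-ene-15,17-dioate
Conditions: Pd(OAc)2 (5 mol%), PPh3 (10 mol%), CO (1 atm), MeOH, Et3N, DMF, 60 °C
Reagents that add atoms: carbon monoxide ([C-]#[O+]); methanol (CO)
Why: Palladium-catalysed alkoxycarbonylation of the enol triflate (oxidative addition, CO insertion, methanolysis) installs C17 as an ester with the double bond fixed at C7=C8.

Step 9
Reactants: 17 dimethyl (5S,9R,10S,13S)-labd-7-ene-15,17-dioate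
Product: 18 (5S,9R,10S,13S)-labd-7-ene-15,17-diol
Conditions: i-Bu2AlH (5 equiv), CH2Cl2, −78 → 0 °C; aq. potassium sodium tartrate
Reagents that add atoms: none
Why: Hydride reduction of both esters gives the primary C15 alcohol and, by 1,2-reduction of the enoate, the allylic C17 alcohol, leaving the trisubstituted alkene alone.

Step 10
Reactants: 18 (5S,9R,10S,13S)-labd-7-ene-15,17-diol
Product: 19 (5S,9R,10S,13S)-labd-7-ene-15,17-diyl diacetate
Conditions: Ac2O, pyridine, DMAP (cat.), CH2Cl2, 25 °C
Reagents that add atoms: acetic anhydride (CC(=O)OC(C)=O)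
Why: DMAP-catalysed acylation of the two primary alcohols should give the diacetate.

**Compound list**
1 | methyl hydrogen (R)-3-methylglutarate, (3R)-5-methoxy-3-methyl-5-oxopentanoic acid | OC(=O)C[C@@H](C)CC(=O)OC | starting material
2 | (3S)-5-hydroxy-3-methylpentanoic acid (lithium salt in the flask) | OC(=O)C[C@@H](C)CCO | intermediate
3 | (4S)-4-methyloxan-2-one | O=C1C[C@@H](C)CCO1 | intermediate
4 | methyl (3R)-5-bromo-3-methylpentanoate | COC(=O)C[C@@H](C)CCBr | intermediate
5 | tert-butyl acetoacetate | CC(=O)CC(=O)OC(C)(C)C | starting material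
6 | 1-tert-butyl 7-methyl (5S)-2-acetyl-5-methylheptanedioate (C2 epimers) | CC(=O)C(CC[C@H](C)CC(=O)OC)C(=O)OC(C)(C)C | intermediate
7 | methyl (3S)-6-[tert-butoxy(trimethylsilyloxy)methylidene]-3-methyl-7-(trimethylsilyloxy)oct-7-enoate | C=C(O[Si](C)(C)C)C(CC[C@H](C)CC(=O)OC)=C(OC(C)(C)C)O[Si](C)(C)C | intermediate
8 | β-cyclocitral, 2,6,6-trimethylcyclohex-1-ene-1-carbaldehyde | CC1=C(C=O)C(C)(C)CCC1 | starting material
9 | 1-tert-butyl 7-methyl (5S)-2-[(3S)-3-hydroxy-3-(2,6,6-trimethylcyclohex-1-en-1-yl)propanoyl]-5-methylheptanedioate (C2 epimers) | CC1=C([C@@H](O)CC(=O)C(CC[C@H](C)CC(=O)OC)C(=O)OC(C)(C)C)C(C)(C)CCC1 | intermediate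
10 | methyl (3S,9S)-9-hydroxy-3-methyl-7-oxo-6-(oxomethylidene)-9-(2,6,6-trimethylcyclohex-1-en-1-yl)nonanoate (acylketene) | CC1=C([C@@H](O)CC(=O)C(CC[C@H](C)CC(=O)OC)=C=O)C(C)(C)CCC1 | intermediate
11 | methyl (3S)-3-methyl-5-[(6S)-2,4-dioxo-6-(2,6,6-trimethylcyclohex-1-en-1-yl)oxan-3-yl]pentanoate (C3 epimers, enolised) | CC1=C([C@@H]2CC(=O)C(CC[C@H](C)CC(=O)OC)C(=O)O2)C(C)(C)CCC1 | intermediate
12 | (1S,8aS)-1-[(3S)-5-methoxy-3-methyl-5-oxopentyl]-5,5,8a-trimethyl-2-oxo-1,2,3,5,6,7,8,8a-octahydronaphthalene-1-carboxylic acid | COC(=O)C[C@@H](C)CC[C@@]1(C(=O)O)C(=O)CC=C2C(C)(C)CCC[C@]12C | intermediate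
13 | methyl (10R,13S)-8-oxo-17-norlabd-5-en-15-oate (C9 epimers; 10β-methyl) | COC(=O)C[C@@H](C)CCC1C(=O)CC=C2C(C)(C)CCC[C@]12C | intermediate
14 | methyl (5S,9R,10S,13S)-8-oxo-17-norlabd-6-en-15-oate | COC(=O)C[C@@H](C)CC[C@H]1C(=O)C=C[C@H]2C(C)(C)CCC[C@]12C | intermediate
15 | methyl (5S,9R,10S,13S)-8-oxo-17-norlabdan-15-oate | COC(=O)C[C@@H](C)CC[C@H]1C(=O)CC[C@H]2C(C)(C)CCC[C@]12C | intermediate
16 | methyl (5S,9R,10S,13S)-8-(trifluoromethylsulfonyloxy)-17-norlabd-7-en-15-oate | COC(=O)C[C@@H](C)CC[C@H]1C(OS(=O)(=O)C(F)(F)F)=CC[C@H]2C(C)(C)CCC[C@]12C | intermediate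
17 | dimethyl (5S,9R,10S,13S)-labd-7-ene-15,17-dioate | COC(=O)C[C@@H](C)CC[C@H]1C(C(=O)OC)=CC[C@H]2C(C)(C)CCC[C@]12C | intermediate
18 | (5S,9R,10S,13S)-labd-7-ene-15,17-diol | OCC[C@@H](C)CC[C@H]1C(CO)=CC[C@H]2C(C)(C)CCC[C@]12C | intermediate
19 | (5S,9R,10S,13S)-labd-7-ene-15,17-diyl diacetate | CC(=O)OCC[C@@H](C)CC[C@H]1C(COC(C)=O)=CC[C@H]2C(C)(C)CCC[C@]12C | target

**Step count and risks**
Total steps: 10. Longest linear sequence: 10 steps (1 → 19); 5 enters at step 3 and 8 at step 5.

Steps most likely to fail: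

Step 5. The aldol addition to the hindered, tetrasubstituted enal may be slow or poorly face-selective. The shift joins two fully substituted carbons, so ionisation of the allylic lactone or β-elimination towards a dienone may compete with it. The fallback sets out from 9, isolated after the aldol stage, and uses known chemistry. The hydroxyl is converted with ClCO2Me and pyridine into 1-tert-butyl 7-methyl (5S)-2-[(3S)-3-(methoxycarbonyloxy)-3-(2,6,6-trimethylcyclohex-1-en-1-yl)propanoyl]-5-methylheptanedioate F1. An intramolecular Tsuji–Trost allylic alkylation (Pd(PPh3)4, THF, 40 °C) should then join C9 to C10 with net retention, because only attack at C10 gives a six-membered ring. This gives tert-butyl (8aS)-1-[(3S)-5-methoxy-3-methyl-5-oxopentyl]-5,5,8a-trimethyl-2-oxo-1,2,3,5,6,7,8,8a-octahydronaphthalene-1-carboxylate F2. CF3CO2H followed by warming removes the tert-butyl group and CO2, and the route is rejoined at 13.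

Step 6. Protonation at C5 may lack facial selectivity and give the cis-fused ketone, or the alkene may not move fully into conjugation before hydrogenation. The fallback sets out from 13 after DBU equilibration of C9. LiN(SiMe3)2 and PhNTf2 should give the dienyl triflate methyl (9R,10R,13S)-8-(trifluoromethylsulfonyloxy)-17-norlabda-5,7-dien-15-oate F3. Alkoxycarbonylation (Pd(OAc)2, PPh3, CO, MeOH, Et3N) should give dimethyl (9R,10R,13S)-labda-5,7-diene-15,17-dioate F4. Dissolving-metal 1,6-reduction (Li, NH3, t-BuOH, −78 °C) protonates C5 on the α face, and NaOMe in MeOH moves the alkene back into conjugation. The route is rejoined at 17, bypassing 15 and 16.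

Step 4. The silyl triflate may cleave the tert-butyl ester or silylate the remote methyl ester, and the diene is prone to hydrolysis. The fallback sets out from 6. Acetone, Ac2O and catalytic H2SO4 should give methyl (3S)-3-methyl-5-(2,2,6-trimethyl-4-oxo-4H-1,3-dioxin-5-yl)pentanoate F5. LiN(SiMe3)2 and Me3SiCl at −78 °C should give the silyl dienol ether methyl (3S)-5-[2,2-dimethyl-6-methylidene-4-(trimethylsilyloxy)-6H-1,3-dioxin-5-yl]-3-methylpentanoate F6. A copper-catalysed enantioselective aldol addition to 8 (Cu(OTf)2, Tol-BINAP of the antipode that gives Si-face attack, (Bu4N)Ph3SiF2, THF, −78 °C) should give methyl (3S)-5-{6-[(2S)-2-hydroxy-2-(2,6,6-trimethylcyclohex-1-en-1-yl)ethyl]-2,2-dimethyl-4-oxo-4H-1,3-dioxin-5-yl}-3-methylpentanoate F7. Heating F7 in toluene releases acetone and gives acylketene 10, so the route is rejoined at lactone 11 and continues to 13 as in step 5.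

Further compounds
F1 | step 5 | 1-tert-butyl 7-methyl (5S)-2-[(3S)-3-(methoxycarbonyloxy)-3-(2,6,6-trimethylcyclohex-1-en-1-yl)propanoyl]-5-methylheptanedioate | CC1=C([C@@H](OC(=O)OC)CC(=O)C(CC[C@H](C)CC(=O)OC)C(=O)OC(C)(C)C)C(C)(C)CCC1
F2 | step 5 | tert-butyl (8aS)-1-[(3S)-5-methoxy-3-methyl-5-oxopentyl]-5,5,8a-trimethyl-2-oxo-1,2,3,5,6,7,8,8a-octahydronaphthalene-1-carboxylate (C1 not controlled) | COC(=O)C[C@@H](C)CCC1(C(=O)OC(C)(C)C)C(=O)CC=C2C(C)(C)CCC[C@]12C
F3 | step 6 | methyl (9R,10R,13S)-8-(trifluoromethylsulfonyloxy)-17-norlabda-5,7-dien-15-oate | COC(=O)C[C@@H](C)CC[C@H]1C(OS(=O)(=O)C(F)(F)F)=CC=C2C(C)(C)CCC[C@]12C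
F4 | step 6 | dimethyl (9R,10R,13S)-labda-5,7-diene-15,17-dioate | COC(=O)C[C@@H](C)CC[C@H]1C(C(=O)OC)=CC=C2C(C)(C)CCC[C@]12C
F5 | step 4 | methyl (3S)-3-methyl-5-(2,2,6-trimethyl-4-oxo-4H-1,3-dioxin-5-yl)pentanoate | COC(=O)C[C@@H](C)CCC1=C(C)OC(C)(C)OC1=O
F6 | step 4 | methyl (3S)-5-[2,2-dimethyl-6-methylidene-4-(trimethylsilyloxy)-6H-1,3-dioxin-5-yl]-3-methylpentanoate | COC(=O)C[C@@H](C)CCC1=C(O[Si](C)(C)C)OC(C)(C)OC1=C
F7 | step 4 | methyl (3S)-5-{6-[(2S)-2-hydroxy-2-(2,6,6-trimethylcyclohex-1-en-1-yl)ethyl]-2,2-dimethyl-4-oxo-4H-1,3-dioxin-5-yl}-3-methylpentanoate | COC(=O)C[C@@H](C)CCC1=C(C[C@H](O)C2=C(C)CCCC2(C)C)OC(C)(C)OC1=O
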